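**Remarks.** The target is numbered as a 6,7,8,9-tetrahydrospiro[benzo[7]annulene-5,1'-cyclohexa-2',5'-dien]-4'-one: ring A = C1–C4/C4a/C9a, ring B = C4a–C5–C6–C7–C8–C9–C9a, ring C = C1'(=C5)–C6'. Open-chain intermediates are numbered along the butyl chain (C1 → C9, C2 → C8, C3 → C7, C4 → C6).
Assumption: the sense of induction of the two chiral catalysts (steps 2 and 4) is assigned by analogy with simple substrates. If it is the opposite on these substrates, the other enantiomer of the catalyst is used.

## Analysis of the target

The molecule has a 2,3,4-trimethoxybenzene (ring A) fused to a seven-membered carbocycle (ring B). Ring B is spiro-linked at C5 to a 3',5'-dimethoxycyclohexa-2',5'-dien-4'-one (ring C). There are three contiguous stereocentres, C7 (R, methyl), C8 (S, methyl) and C9 (R, benzylic acetate). They are all-trans around ring B, which is an all-syn triad in the open chain. C5 is quaternary but not stereogenic, because its two ring-C arms (C2'H=C3'(OMe) and C6'H=C5'(OMe)) are identical. The feature that drives the plan is this: C5 carries two C–C bonds, to C4a of ring A and to C6H2, that lead back to the same fragment, and its other two substituents are the symmetric arms of a syringol ring. C5 is therefore the para carbon of 2,6-dimethoxyphenol, bonded twice. The dienone is labile to acid (1,2-aryl shift from C5 to C2'/C6', the dienone–phenol rearrangement) and to reduction. The C9 acetate sits on a benzylic carbon para to a methoxy group and ionises easily; once deacylated, O9 lies 1,4 to C6. The difficulty is the quaternary C5 attached to a di-ortho-substituted arene inside a seven-membered ring, and a stereotriad whose C7/C8 methyl groups have no heteroatom to steer them.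

## Retrosynthetic reasoning

**C5–C4a and C5–C6 (key disconnection).** Both bonds at the spiro carbon are cut in one operation. This gives the open-chain aryl bromide/primary mesylate 9 and the commercial phenol boronate 10. Cutting here removes ring B, the quaternary centre and the dienone together, and leaves a monocyclic precursor with the stereotriad on a flexible chain. Forward, the boron-bearing carbon of 10 is first arylated (Suzuki–Miyaura) to the phenolate 11; the same carbon, now the para carbon of a phenolate, then displaces the mesylate. The medium is basic and non-oxidising, so neither the dienone nor the benzylic acetate is exposed to acid or oxidant.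

**C4–O (mesylate) and C3–H/C4–O.** Mesylate 9 comes from primary alcohol 8. Alcohol 8 comes from the 1,1-disubstituted alkene 6 by anti-Markovnikov hydration via the boronate 7. This is the only place where the C3 (→ C7) stereocentre is made. A catalyst-controlled hydroboration is chosen because uncatalysed hydroboration of a 2-methyl-1-alkene with an allylic methyl stereocentre is expected to favour the other (2,3-anti) isomer.

**O-acetyl.** Acetate 6 comes from alcohol 5. The acetate is put on early because it is in the target and because it masks O1, which would otherwise close a tetrahydrofuran onto C4 as soon as C4 carries a leaving group.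

**C1–C2.** Alcohol 5 is cut between the carbinol carbon and C2 into aldehyde 4 and the Z-configured 2-methylcrotyl boronate 3. One allylboration forms this bond, sets C1 and C2 (→ C9, C8) in the syn relationship, and delivers the isopropenyl group that holds C3 and C4 at the right oxidation level.

**C–B.** Boronate 3 is the 1,4-hydroboration product of isoprene 1 with pinacolborane 2; the s-cis diene fixes the Z geometry.

## Alternatives that were turned down

**Alternative 1:** (textbook) Cut only C5–C4a. Forward key step: hypervalent-iodine oxidation of the phenolic 1,4-diarylbutane A1 in a fluoro alcohol, with para attack of ring A on the phenoxenium ion. It was turned down for three reasons. The closure runs in an oxidising, acidic, ionising medium, in which the product dienone can rearrange by aryl shift to C2'/C6' and the C9 acetate on the most electron-rich ring can ionise. It forms one bond only, so the C6–aryl bond needs a separate sp3–sp2 coupling. It is not shorter than the chosen route. It is kept as the fallback for the key step.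

**Alternative 2:** Cut C4a–C5 and C9a–C9, i.e. annulate ring A onto a chain. Forward key step: Catellani reaction of 1-iodo-2,3,4-trimethoxybenzene A2 with the mixed anhydride A3 (ortho C–H acylation, then ipso dearomative arylation of the tethered phenol) to the spiro ketone A4. It was turned down because:
- the secondary C9 cannot be introduced by ortho-alkylation, so an anhydride is needed, and this acylates the free phenol;
- the termination needs an eight-membered palladacycle at a di-ortho-substituted aryl–Pd;
- C8 is epimerisable next to the ketone at the reaction temperature;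
- C9 would still have to be set by hydride reduction beside the dienone carbonyl, followed by acetylation.

**Alternative 3:** Cut C5–C6 oxidatively. Forward key step: oxidation of the biaryl phenol A5 to its phenoxenium ion and attack of the isopropenyl CH2 on C1' (7-endo cation–olefin closure) to the alkene A6. It was turned down because the tertiary C7 cation can only eliminate. C7 would then have to be set by reducing an alkene in the presence of the reducible cross-conjugated dienone, with neither chemoselectivity nor facial selectivity secured. The oxidative, acidic medium of Alternative 1 also returns.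

Key step: step 6

## Route

Step 1
Reactants: 1 isoprene (2-methylbuta-1,3-diene); 2 pinacolborane (4,4,5,5-tetramethyl-1,3,2-dioxaborolane)
Product: 3 (Z)-4,4,5,5-tetramethyl-2-(2-methylbut-2-en-1-yl)-1,3,2-dioxaborolane
Conditions: FeCl2 complex of a 2-(aryliminomethyl)pyridine ligand (4 mol %), Mg (10 mol %), Et2O, 23 °C
Reagents that add atoms: none
Why: Iron-catalysed 1,4-hydroboration of a 2-substituted 1,3-diene; the diene reacts s-cis, so CH2B (C1) and the new CH3 (C4) end up cis on the C2=C3 bond (Z-crotyl-type geometry), and the N-aryl group of the ligand is chosen for boron delivery to C1, the terminus next to the methyl-bearing carbon.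

Step 2
Reactants: 4 2-bromo-3,4,5-trimethoxybenzaldehyde; 3 (Z)-4,4,5,5-tetramethyl-2-(2-methylbut-2-en-1-yl)-1,3,2-dioxaborolane
Product: 5 (1R,2S)-1-(2-bromo-3,4,5-trimethoxyphenyl)-2,3-dimethylbut-3-en-1-ol
Conditions: (R)-TRIP [(R)-3,3'-bis(2,4,6-triisopropylphenyl)-BINOL hydrogen phosphate] (5 mol %), 4 Å MS, toluene, −30 → 0 °C; aqueous work-up
Reagents that add atoms: none
Why: Chiral-phosphoric-acid-catalysed allylboration through a closed chair transition state (Type I): the Z γ-methyl is axial and the aryl group equatorial, which should give the 1,2-syn product, and the acid bound to the boronate oxygen and the formyl hydrogen should select the Re face of the aldehyde (1R); the allyl transposition leaves C3/C4 as the isopropenyl group.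

Step 3
Reactants: 5 (1R,2S)-1-(2-bromo-3,4,5-trimethoxyphenyl)-2,3-dimethylbut-3-en-1-ol
Product: 6 (1R,2S)-1-(2-bromo-3,4,5-trimethoxyphenyl)-2,3-dimethylbut-3-en-1-yl acetate
Conditions: Ac2O, DMAP (cat.), pyridine, 0 → 23 °C
Reagents that add atoms: acetic anhydride, CC(=O)OC(C)=O
Why: DMAP-catalysed acylation of a secondary benzylic alcohol; no stereocentre is touched, and the acetate is both the ester of the target and the mask that keeps O1 from attacking C4 later.

Step 4
Reactants: 6 (1R,2S)-1-(2-bromo-3,4,5-trimethoxyphenyl)-2,3-dimethylbut-3-en-1-yl acetate; 2 pinacolborane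
Product: 8 (1R,2S,3S)-1-(2-bromo-3,4,5-trimethoxyphenyl)-4-hydroxy-2,3-dimethylbutyl acetate, via alkyl pinacol boronate 7 (not isolated)
Conditions: CuCl (5 mol %), (R)-DTBM-SEGPHOS (5.5 mol %), KOt-Bu (10 mol %), cyclohexane, 23 °C; then NaBO3·4H2O, THF/H2O, 23 °C
Reagents that add atoms: sodium perborate, [Na+].[Na+].O[B-]1(O)OO[B-](O)(O)OO1
Why: Copper-hydride-catalysed enantioselective anti-Markovnikov hydroboration of a 1,1-disubstituted alkene: the ligand-bound Cu–H differentiates methyl from the branched C2 substituent and delivers H to one face of C3 under catalyst control (the descriptor changes from 3R in 7 to 3S in 8 only because of CIP priorities); perborate oxidises the C–B bond with retention and is mild enough for the acetate, and the aryl bromide and the ester are not expected to react with the copper hydride at 23 °C.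

Step 5
Reactants: 8 (1R,2S,3S)-1-(2-bromo-3,4,5-trimethoxyphenyl)-4-hydroxy-2,3-dimethylbutyl acetate
Product: 9 (1R,2S,3S)-1-(2-bromo-3,4,5-trimethoxyphenyl)-2,3-dimethyl-4-[(methylsulfonyl)oxy]butyl acetate
Conditions: MsCl, Et3N, CH2Cl2, −10 °C
Reagents that add atoms: methanesulfonyl chloride, CS(=O)(=O)Cl
Why: Sulfonylation of the only free (primary) hydroxyl; the acetate on O1 prevents the 5-exo cyclisation to a tetrahydrofuran that a 1,4-diol monosulfonate would undergo.

Step 6
Reactants: 9 (1R,2S,3S)-1-(2-bromo-3,4,5-trimethoxyphenyl)-2,3-dimethyl-4-[(methylsulfonyl)oxy]butyl acetate; 10 2,6-dimethoxy-4-(4,4,5,5-tetramethyl-1,3,2-dioxaborolan-2-yl)phenol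
Product: 12 (7R,8S,9R)-2,3,3',4,5'-pentamethoxy-7,8-dimethyl-4'-oxo-6,7,8,9-tetrahydrospiro[benzo[7]annulene-5,1'-cyclohexa[2,5]dien]-9-yl acetate (the target), via biaryl phenolate mesylate 11 (not isolated)
Conditions: Pd(OAc)2 (5 mol %), SPhos (10 mol %), K3PO4 (4 equiv), toluene/H2O 10:1 (0.02 M), 70 °C; then t-AmOH added (to 0.005 M), 95 °C
Reagents that add atoms: none
Why: Proposed new method: a Suzuki–Miyaura coupling and an Ar1-type phenolate para-alkylation (alkylative dearomatisation) are run in one flask, so that the para carbon of phenol 10 is bonded twice, first as the boron-bearing carbon and then as the para carbon of the phenolate; each half is a known reaction type (coupling of unprotected 4-hydroxyarylboronates with di-ortho-substituted aryl bromides; base-induced spirodienone formation from para-(ω-sulfonyloxyalkyl)phenols), while their sequence and the seven-membered ring are not. Pd(0)/SPhos inserts into the C–Br bond of 9 (the primary sp3 mesylate is inert to this catalyst), and transmetalation with the boronate and reductive elimination give phenolate 11. In 11 the carbon para to O−, which is the biaryl carbon C1', carries the largest carbon coefficient of the phenolate, and the twisted biaryl axis holds the C4 mesylate over the face of the phenol ring at that carbon; SN2 displacement (7-exo-tet) closes ring B, creates the quaternary C5 and leaves the cross-conjugated dienone, which cannot re-aromatise because C5 has no hydrogen. No stereocentre is formed: C5 lies on the local mirror plane of ring C, the displacement occurs at a CH2 group, and the weak base leaves C7, C8 and C9 untouched. The selectivity needed is C- over O-alkylation: intramolecular O-alkylation and ortho-C attack are out of geometric reach (the oxygen is para to the tether and the ortho carbons carry OMe), so only bimolecular O-alkylation competes, and this is disfavoured by the high dilution, the two methoxy groups flanking the oxygen and the protic tertiary alcohol. The acetate must survive, which is why a phosphate and not an alkoxide is the base; without it O1 would close the tetrahydrofuran by 5-exo attack on C4.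

## Compound list

1 | isoprene (2-methylbuta-1,3-diene) | C=CC(C)=C | starting material
2 | pinacolborane (4,4,5,5-tetramethyl-1,3,2-dioxaborolane) | B1OC(C)(C)C(C)(C)O1 | starting material
3 | (Z)-4,4,5,5-tetramethyl-2-(2-methylbut-2-en-1-yl)-1,3,2-dioxaborolane | C/C=C(/C)CB1OC(C)(C)C(C)(C)O1 | intermediate
4 | 2-bromo-3,4,5-trimethoxybenzaldehyde | COc1cc(C=O)c(Br)c(OC)c1OC | starting material
5 | (1R,2S)-1-(2-bromo-3,4,5-trimethoxyphenyl)-2,3-dimethylbut-3-en-1-ol | C=C(C)[C@H](C)[C@@H](O)c1cc(OC)c(OC)c(OC)c1Br | intermediate
6 | (1R,2S)-1-(2-bromo-3,4,5-trimethoxyphenyl)-2,3-dimethylbut-3-en-1-yl acetate | C=C(C)[C@H](C)[C@@H](OC(C)=O)c1cc(OC)c(OC)c(OC)c1Br | intermediate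
7 | (1R,2S,3R)-1-(2-bromo-3,4,5-trimethoxyphenyl)-2,3-dimethyl-4-(4,4,5,5-tetramethyl-1,3,2-dioxaborolan-2-yl)butyl acetate | CC1(C)OB(C[C@@H](C)[C@H](C)[C@@H](OC(C)=O)c2cc(OC)c(OC)c(OC)c2Br)OC1(C)C | intermediate
8 | (1R,2S,3S)-1-(2-bromo-3,4,5-trimethoxyphenyl)-4-hydroxy-2,3-dimethylbutyl acetate | OC[C@@H](C)[C@H](C)[C@@H](OC(C)=O)c1cc(OC)c(OC)c(OC)c1Br | intermediate
9 | (1R,2S,3S)-1-(2-bromo-3,4,5-trimethoxyphenyl)-2,3-dimethyl-4-[(methylsulfonyl)oxy]butyl acetate | CS(=O)(=O)OC[C@@H](C)[C@H](C)[C@@H](OC(C)=O)c1cc(OC)c(OC)c(OC)c1Br | intermediate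
10 | 2,6-dimethoxy-4-(4,4,5,5-tetramethyl-1,3,2-dioxaborolan-2-yl)phenol | COc1cc(B2OC(C)(C)C(C)(C)O2)cc(OC)c1O | starting material
11 | (1R,2S,3S)-1-[2-(4-hydroxy-3,5-dimethoxyphenyl)-3,4,5-trimethoxyphenyl]-2,3-dimethyl-4-[(methylsulfonyl)oxy]butyl acetate (present in the flask as its potassium phenolate) | CS(=O)(=O)OC[C@@H](C)[C@H](C)[C@@H](OC(C)=O)c1cc(OC)c(OC)c(OC)c1-c1cc(OC)c(O)c(OC)c1 | intermediate
12 | (7R,8S,9R)-2,3,3',4,5'-pentamethoxy-7,8-dimethyl-4'-oxo-6,7,8,9-tetrahydrospiro[benzo[7]annulene-5,1'-cyclohexa[2,5]dien]-9-yl acetate | COC1=CC2(C=C(OC)C1=O)C[C@@H](C)[C@H](C)[C@@H](OC(C)=O)c1cc(OC)c(OC)c(OC)c12 | target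

## Step count and risks

Total step count: 6. Longest linear sequence: 6 steps (1 → 3 → 5 → 6 → 8 → 9 → 12); 5 steps from aldehyde 4.

**Step 6 (key step, Proposed new method).** Three things are most likely to go wrong:
- Bimolecular O-alkylation (oligomerisation) may outrun the seven-membered C-alkylation of 11.
- The mesylate or the acetate may be hydrolysed during the coupling; loss of the acetate is followed by 5-exo closure of O1 onto C4.
- The electron-rich boronate may undergo protodeboronation before transmetalation.

The fallback uses known chemistry and closes the other bond at C5 oxidatively. It sets out from boronate 3 and returns at 12. Boronate 3 is added to purchased 3,4,5-trimethoxybenzaldehyde under the conditions of step 2 to give (1R,2S)-2,3-dimethyl-1-(3,4,5-trimethoxyphenyl)but-3-en-1-ol F1. This is acetylated as in step 3 to (1R,2S)-2,3-dimethyl-1-(3,4,5-trimethoxyphenyl)but-3-en-1-yl acetate F2. Copper-hydride hydroboration as in step 4, without oxidation, gives (1R,2S,3R)-2,3-dimethyl-4-(4,4,5,5-tetramethyl-1,3,2-dioxaborolan-2-yl)-1-(3,4,5-trimethoxyphenyl)butyl acetate F3. Without an aryl bromide in the molecule, F3 can be cross-coupled (Pd(OAc)2/RuPhos, K2CO3, toluene/H2O) with purchased 4-bromo-2,6-dimethoxyphenol to (1R,2S,3R)-4-(4-hydroxy-3,5-dimethoxyphenyl)-2,3-dimethyl-1-(3,4,5-trimethoxyphenyl)butyl acetate F4, the same compound as A1. Oxidation of F4 with PhI(OCOCF3)2 in CF3CH2OH at −40 °C should give 12 by phenol para-oxidative coupling, quenched cold with base to spare the dienone.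

**Step 4.** The catalyst has to override the substrate's own facial preference at an α-branched alkene. Slow hydrocupration and poor facial selectivity at C3 are the likely failure; partial reduction of the acetate by copper hydride is a second possibility. The fallback sets out from 6 and returns at 8. Allylic oxidation of the isopropenyl methyl group (SeO2 cat., t-BuOOH, CH2Cl2) gives (1R,2S)-1-(2-bromo-3,4,5-trimethoxyphenyl)-3-(hydroxymethyl)-2-methylbut-3-en-1-yl acetate F5. Homogeneous asymmetric hydrogenation of this 2-substituted allylic alcohol (Ru–BINAP dicarboxylate or a cationic Ir–phosphinooxazoline, H2) then sets C3 with the hydroxyl as anchor and gives 8. The former =CH2 becomes the methyl group; the aryl bromide is not touched by these catalysts.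

**Step 2.** The electron-rich, ortho-brominated aldehyde reacts slowly, so an uncatalysed background allylboration may erode enantioface selectivity, and any E isomer in 3 would erode the syn selectivity. The fallback sets out from 4 and returns at 5. An Evans syn-aldol reaction of 4 with (R)-4-benzyl-3-propionyloxazolidin-2-one (Bu2BOTf, i-Pr2NEt, CH2Cl2, −78 °C) gives (R)-4-benzyl-3-[(2R,3R)-3-(2-bromo-3,4,5-trimethoxyphenyl)-3-hydroxy-2-methylpropanoyl]oxazolidin-2-one F6. Transamidation (MeONHMe·HCl, AlMe3) gives (2R,3R)-3-(2-bromo-3,4,5-trimethoxyphenyl)-3-hydroxy-N-methoxy-N,2-dimethylpropanamide F7. Excess MeMgBr gives (3R,4R)-4-(2-bromo-3,4,5-trimethoxyphenyl)-4-hydroxy-3-methylbutan-2-one F8. Non-basic methylenation with the Tebbe reagent then gives 5.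

**Step 1.** Regiochemical leakage (boron delivered to C4, giving the prenyl boronate) or loss of Z geometry would pass into step 2 as constitutional and anti isomers. The fallback sets out from 2 and returns at 3. Ruthenium-catalysed trans-hydroboration of but-2-yne with 2 ([Cp*Ru(MeCN)3]PF6, CH2Cl2) gives (E)-2-(but-2-en-2-yl)-4,4,5,5-tetramethyl-1,3,2-dioxaborolane F9. Matteson homologation (BrCH2Cl, n-BuLi, THF, −78 °C) inserts CH2 into the C–B bond with retention of the alkene geometry and gives 3.

## Further compounds

F1 | step 6 | (1R,2S)-2,3-dimethyl-1-(3,4,5-trimethoxyphenyl)but-3-en-1-ol | C=C(C)[C@H](C)[C@@H](O)c1cc(OC)c(OC)c(OC)c1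
F2 | step 6 | (1R,2S)-2,3-dimethyl-1-(3,4,5-trimethoxyphenyl)but-3-en-1-yl acetate | C=C(C)[C@H](C)[C@@H](OC(C)=O)c1cc(OC)c(OC)c(OC)c1
F3 | step 6 | (1R,2S,3R)-2,3-dimethyl-4-(4,4,5,5-tetramethyl-1,3,2-dioxaborolan-2-yl)-1-(3,4,5-trimethoxyphenyl)butyl acetate | CC1(C)OB(C[C@@H](C)[C@H](C)[C@@H](OC(C)=O)c2cc(OC)c(OC)c(OC)c2)OC1(C)C
F4 | step 6 | (1R,2S,3R)-4-(4-hydroxy-3,5-dimethoxyphenyl)-2,3-dimethyl-1-(3,4,5-trimethoxyphenyl)butyl acetate | COc1cc(C[C@@H](C)[C@H](C)[C@@H](OC(C)=O)c2cc(OC)c(OC)c(OC)c2)cc(OC)c1O
F5 | step 4 | (1R,2S)-1-(2-bromo-3,4,5-trimethoxyphenyl)-3-(hydroxymethyl)-2-methylbut-3-en-1-yl acetate | C=C(CO)[C@H](C)[C@@H](OC(C)=O)c1cc(OC)c(OC)c(OC)c1Br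
F6 | step 2 | (R)-4-benzyl-3-[(2R,3R)-3-(2-bromo-3,4,5-trimethoxyphenyl)-3-hydroxy-2-methylpropanoyl]oxazolidin-2-one | O=C(N1C(=O)OC[C@H]1Cc1ccccc1)[C@H](C)[C@@H](O)c1cc(OC)c(OC)c(OC)c1Br
F7 | step 2 | (2R,3R)-3-(2-bromo-3,4,5-trimethoxyphenyl)-3-hydroxy-N-methoxy-N,2-dimethylpropanamide | CON(C)C(=O)[C@H](C)[C@@H](O)c1cc(OC)c(OC)c(OC)c1Br
F8 | step 2 | (3R,4R)-4-(2-bromo-3,4,5-trimethoxyphenyl)-4-hydroxy-3-methylbutan-2-one | CC(=O)[C@H](C)[C@@H](O)c1cc(OC)c(OC)c(OC)c1Br
F9 | step 1 | (E)-2-(but-2-en-2-yl)-4,4,5,5-tetramethyl-1,3,2-dioxaborolane | C/C=C(/C)B1OC(C)(C)C(C)(C)O1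
A1 | alternative 1 | (1R,2S,3R)-4-(4-hydroxy-3,5-dimethoxyphenyl)-2,3-dimethyl-1-(3,4,5-trimethoxyphenyl)butyl acetate | COc1cc(C[C@@H](C)[C@H](C)[C@@H](OC(C)=O)c2cc(OC)c(OC)c(OC)c2)cc(OC)c1O
A2 | alternative 2 | 1-iodo-2,3,4-trimethoxybenzene | COc1ccc(I)c(OC)c1OC
A3 | alternative 2 | (2S,3R)-4-(4-hydroxy-3,5-dimethoxyphenyl)-2,3-dimethylbutanoic pivalic anhydride | CC(C)(C)C(=O)OC(=O)[C@@H](C)[C@H](C)Cc1cc(OC)c(O)c(OC)c1
A4 | alternative 2 | (7R,8S)-2,3,3',4,5'-pentamethoxy-7,8-dimethyl-7,8-dihydrospiro[benzo[7]annulene-5,1'-cyclohexa[2,5]diene]-4',9(6H)-dione | COC1=CC2(C=C(OC)C1=O)C[C@@H](C)[C@H](C)C(=O)c1cc(OC)c(OC)c(OC)c12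
A5 | alternative 3 | (1R,2S)-1-[2-(4-hydroxy-3,5-dimethoxyphenyl)-3,4,5-trimethoxyphenyl]-2,3-dimethylbut-3-en-1-yl acetate | C=C(C)[C@H](C)[C@@H](OC(C)=O)c1cc(OC)c(OC)c(OC)c1-c1cc(OC)c(O)c(OC)c1
A6 | alternative 3 | (8S,9R)-2,3,3',4,5'-pentamethoxy-8-methyl-7-methylidene-4'-oxo-6,7,8,9-tetrahydrospiro[benzo[7]annulene-5,1'-cyclohexa[2,5]dien]-9-yl acetate | COC1=CC2(C=C(OC)C1=O)CC(=C)[C@H](C)[C@@H](OC(C)=O)c1cc(OC)c(OC)c(OC)c12
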